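**Assumption:** nortopsentin C has no stereogenic element, so the "single enantiomer" is the one achiral compound. The imidazole N–H tautomers interconvert, and the target is drawn as in the given SMILES.

## Retrosynthetic overview
1. Nortopsentin C comes from its bis(N-tosyl) derivative by hydrolysis of both sulfonamides. Both indole rings are bought intact.
2. The imidazole is the only ring built, and it is built last. An α-acylamino ketone cyclocondenses with ammonia, which supplies N3 and closes C4–N3 and C2–N3.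
3. The α-acylamino ketone comes from oxidation of a β-hydroxy amide. That amide (the N1–C2 bond) joins a 2-amino-1-(indol-3-yl)ethanol to 1-tosylindole-3-carboxylic acid.
4. The amino alcohol comes from a nitro alcohol, made by the intermolecular Henry (nitroaldol) addition of nitromethane to 6-bromo-1-tosylindole-3-carbaldehyde. This is the key C–C bond, imidazole C4–C5.
5. The two carbonyl partners come from 6-bromoindole (Vilsmeier, then tosylation) and indole-3-carbaldehyde (tosylation, then Pinnick oxidation).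

## Route

Step 1
Reactants: 1 6-bromo-1H-indole
Product: 3 6-bromo-1H-indole-3-carbaldehyde, via iminium chloride 2 (not isolated)
Conditions: POCl3 (1.2 equiv), DMF, 0 → 40 °C; then aq NaOH, 0 °C → brief reflux
Reagents that add atoms: N,N-dimethylformamide CN(C)C=O; water O
Why: In this Vilsmeier–Haack formylation the chloroiminium ion attacks the most nucleophilic position, indole C3, and basic hydrolysis of the iminium salt releases the aldehyde while the aryl bromide stays inert.

Step 2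
Reactants: 3 6-bromo-1H-indole-3-carbaldehyde
Product: 4 6-bromo-1-tosyl-1H-indole-3-carbaldehyde
Conditions: TsCl (1.2 equiv), Et3N (2 equiv), DMAP (0.1 equiv), CH2Cl2, 0 °C → rt
Reagents that add atoms: p-toluenesulfonyl chloride Cc1ccc(cc1)S(=O)(=O)Cl
Why: DMAP-catalysed N-sulfonylation of the acidic 3-formylindole N–H removes the vinylogous-amide donation, so this aldehyde and the later ketone react as normal aryl carbonyl groups.

Step 3
Reactants: 4 6-bromo-1-tosyl-1H-indole-3-carbaldehyde; 5 nitromethane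
Product: 6 (±)-1-(6-bromo-1-tosyl-1H-indol-3-yl)-2-nitroethanol
Conditions: MeNO2 (10 equiv), Et3N (0.3 equiv), THF, 0 °C → rt, 24 h; AcOH quench
Reagents that add atoms: none
Why: In this intermolecular Henry (nitroaldol) addition, which has no by-product, the nitronate of 5 adds to the activated aldehyde to form the future imidazole C4–C5 bond, excess nitromethane drives the equilibrium, the mild amine base avoids dehydration, and the racemic carbinol centre does not matter because step 8 erases it.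

Step 4
Reactants: 6 (±)-1-(6-bromo-1-tosyl-1H-indol-3-yl)-2-nitroethanol
Product: 7 (±)-2-amino-1-(6-bromo-1-tosyl-1H-indol-3-yl)ethanol
Conditions: Zn dust (20 equiv), AcOH/THF 1:1, 0 °C → rt; filter, aq NH3/EtOAc work-up
Reagents that add atoms: none
Why: Dissolving-metal reduction of the aliphatic nitro group in an acidic medium excludes the base-induced retro-Henry reaction and leaves the aryl bromide, the sulfonamide and the N-tosyl-deactivated carbinol untouched.

Step 5
Reactants: 8 1H-indole-3-carbaldehyde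
Product: 9 1-tosyl-1H-indole-3-carbaldehyde
Conditions: TsCl (1.2 equiv), Et3N (2 equiv), DMAP (0.1 equiv), CH2Cl2, 0 °C → rt
Reagents that add atoms: p-toluenesulfonyl chloride Cc1ccc(cc1)S(=O)(=O)Cl
Why: This is the same DMAP-catalysed N-sulfonylation as in step 2, and it gives an acyl partner whose later amide carbonyl is electrophilic enough for ring closure.

Step 6
Reactants: 9 1-tosyl-1H-indole-3-carbaldehyde
Product: 10 1-tosyl-1H-indole-3-carboxylic acid
Conditions: NaClO2 (2 equiv), NaH2PO4 (2 equiv), 2-methyl-2-butene (10 equiv), t-BuOH/THF/H2O, rt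
Reagents that add atoms: sodium chlorite [Na+].[O-]Cl=O
Why: Pinnick oxidation converts the aldehyde to the acid at buffered pH, which preserves the base-labile N-tosyl group, and the alkene traps HOCl before it can chlorinate the indole.

Step 7
Reactants: 7 (±)-2-amino-1-(6-bromo-1-tosyl-1H-indol-3-yl)ethanol; 10 1-tosyl-1H-indole-3-carboxylic acid
Product: 12 (±)-N-[2-(6-bromo-1-tosyl-1H-indol-3-yl)-2-hydroxyethyl]-1-tosyl-1H-indole-3-carboxamide, via benzotriazolyl ester 11 (not isolated)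
Conditions: EDC·HCl (1.3 equiv), HOBt (1.3 equiv), CH2Cl2/DMF, 0 °C → rt
Reagents that add atoms: none
Why: In this carbodiimide/HOBt amide coupling the moderately reactive OBt ester acylates the primary amine much faster than the secondary alcohol, so no hydroxyl protection is needed.

Step 8
Reactants: 12 (±)-N-[2-(6-bromo-1-tosyl-1H-indol-3-yl)-2-hydroxyethyl]-1-tosyl-1H-indole-3-carboxamide
Product: 13 N-[2-(6-bromo-1-tosyl-1H-indol-3-yl)-2-oxoethyl]-1-tosyl-1H-indole-3-carboxamide
Conditions: Dess–Martin periodinane (1.3 equiv), CH2Cl2, rt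
Reagents that add atoms: none
Why: Dess–Martin oxidation of the secondary carbinol works under neutral conditions that spare both N-tosylindoles and the amide, and it removes the only stereocentre of the route.

Step 9
Reactants: 13 N-[2-(6-bromo-1-tosyl-1H-indol-3-yl)-2-oxoethyl]-1-tosyl-1H-indole-3-carboxamide
Product: 15 4-(6-bromo-1-tosyl-1H-indol-3-yl)-2-(1-tosyl-1H-indol-3-yl)-1H-imidazole, via ketimine 14 (not isolated)
Conditions: NH4OAc (30 equiv), AcOH, 110 °C, 8–12 h
Reagents that add atoms: ammonium acetate CC(=O)[O-].[NH4+]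
Why: In this Davidson-type imidazole synthesis ammonia condenses with the N-tosyl-activated ketone, the imine nitrogen closes onto the amide carbonyl with loss of two waters, aromatisation drives the reaction, and any partly detosylated product converges in step 10.

Step 10
Reactants: 15 4-(6-bromo-1-tosyl-1H-indol-3-yl)-2-(1-tosyl-1H-indol-3-yl)-1H-imidazole
Product: 16 nortopsentin C, 4-(6-bromo-1H-indol-3-yl)-2-(1H-indol-3-yl)-1H-imidazole
Conditions: 5 M aq NaOH (10 equiv), 1,4-dioxane, 90 °C, N2; then 1 M HCl to pH ≈ 8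
Reagents that add atoms: none
Why: Hydroxide attacks sulfur and expels each indolide in a plain sulfonamide hydrolysis, the alcohol-free medium prevents alkyl tosylate formation and hence N-alkylation, and the aryl bromide is inert.

## Compound list
1 | 6-bromo-1H-indole | Brc1ccc2cc[nH]c2c1 | starting material
2 | [(6-bromo-1H-indol-3-yl)methylidene]dimethyliminium chloride | C[N+](C)=Cc1c[nH]c2cc(Br)ccc12.[Cl-] | intermediate (not isolated)
3 | 6-bromo-1H-indole-3-carbaldehyde | O=Cc1c[nH]c2cc(Br)ccc12 | intermediate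
4 | 6-bromo-1-tosyl-1H-indole-3-carbaldehyde | O=Cc1cn(S(=O)(=O)c2ccc(C)cc2)c2cc(Br)ccc12 | intermediate
5 | nitromethane | C[N+](=O)[O-] | starting material
6 | (±)-1-(6-bromo-1-tosyl-1H-indol-3-yl)-2-nitroethanol | OC(C[N+](=O)[O-])c1cn(S(=O)(=O)c2ccc(C)cc2)c2cc(Br)ccc12 | intermediate
7 | (±)-2-amino-1-(6-bromo-1-tosyl-1H-indol-3-yl)ethanol | NCC(O)c1cn(S(=O)(=O)c2ccc(C)cc2)c2cc(Br)ccc12 | intermediate
8 | 1H-indole-3-carbaldehyde | O=Cc1c[nH]c2ccccc12 | starting material
9 | 1-tosyl-1H-indole-3-carbaldehyde | O=Cc1cn(S(=O)(=O)c2ccc(C)cc2)c2ccccc12 | intermediate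
10 | 1-tosyl-1H-indole-3-carboxylic acid | OC(=O)c1cn(S(=O)(=O)c2ccc(C)cc2)c2ccccc12 | intermediate
11 | benzotriazol-1-yl 1-tosyl-1H-indole-3-carboxylate | O=C(On1nnc2ccccc12)c1cn(S(=O)(=O)c2ccc(C)cc2)c2ccccc12 | intermediate (not isolated)
12 | (±)-N-[2-(6-bromo-1-tosyl-1H-indol-3-yl)-2-hydroxyethyl]-1-tosyl-1H-indole-3-carboxamide | O=C(NCC(O)c1cn(S(=O)(=O)c2ccc(C)cc2)c2cc(Br)ccc12)c1cn(S(=O)(=O)c2ccc(C)cc2)c2ccccc12 | intermediate
13 | N-[2-(6-bromo-1-tosyl-1H-indol-3-yl)-2-oxoethyl]-1-tosyl-1H-indole-3-carboxamide | O=C(NCC(=O)c1cn(S(=O)(=O)c2ccc(C)cc2)c2cc(Br)ccc12)c1cn(S(=O)(=O)c2ccc(C)cc2)c2ccccc12 | intermediate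
14 | N-[2-(6-bromo-1-tosyl-1H-indol-3-yl)-2-iminoethyl]-1-tosyl-1H-indole-3-carboxamide | O=C(NCC(=N)c1cn(S(=O)(=O)c2ccc(C)cc2)c2cc(Br)ccc12)c1cn(S(=O)(=O)c2ccc(C)cc2)c2ccccc12 | intermediate (not isolated)
15 | 4-(6-bromo-1-tosyl-1H-indol-3-yl)-2-(1-tosyl-1H-indol-3-yl)-1H-imidazole | Cc1ccc(cc1)S(=O)(=O)n1cc(-c2c[nH]c(-c3cn(S(=O)(=O)c4ccc(C)cc4)c4ccccc34)n2)c2ccc(Br)cc12 | intermediate
16 | nortopsentin C | Brc1ccc2c(-c3c[nH]c(-c4c[nH]c5ccccc45)n3)c[nH]c2c1 | target

## Totals
Total step count: 10.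
Longest linear sequence: 8 (steps 1, 2, 3, 4, 7, 8, 9, 10). Steps 5 and 6 form the side branch.

## Three steps most likely to fail, with fallbacks

**Step 3 (Henry addition).** The addition is reversible, and the adduct may partly dehydrate.
- The fallback sets out from 3 and accepts the dehydration in the N–H series.
- Condensing 3 with nitromethane 5 (NH4OAc, reflux) gives (E)-6-bromo-3-(2-nitrovinyl)-1H-indole F1.
- NaBH4 in THF/MeOH reduces the alkene to 6-bromo-3-(2-nitroethyl)-1H-indole F2.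
- Zn/HCl in MeOH then gives 6-bromotryptamine F3.
- EDC/HOBt coupling with acid 10 gives N-[2-(6-bromo-1H-indol-3-yl)ethyl]-1-tosyl-1H-indole-3-carboxamide F4.
- DDQ in THF/H2O (9:1) oxidises the position next to the electron-rich free indole to give N-[2-(6-bromo-1H-indol-3-yl)-2-oxoethyl]-1-tosyl-1H-indole-3-carboxamide F5.
- Selective tosylation of the acidic 3-acylindole N–H (TsCl, Et3N, DMAP) brings the material back to the route at 13.

**Step 4 (nitro reduction on the free nitro alcohol).** The reduction may stall at the hydroxylamine, or the indolyl carbinol may ionise in acid.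
- The fallback sets out from 6 and masks the carbinol first, so that a non-acidic reductant can be used without retro-Henry cleavage.
- TBSOTf/2,6-lutidine gives (±)-6-bromo-3-[1-(tert-butyldimethylsilyloxy)-2-nitroethyl]-1-tosyl-1H-indole F6.
- Nickel boride (NiCl2·6H2O, NaBH4, MeOH, 0 °C, short contact) gives (±)-2-(6-bromo-1-tosyl-1H-indol-3-yl)-2-(tert-butyldimethylsilyloxy)ethanamine F7.
- EDC/HOBt coupling with 10 gives (±)-N-[2-(6-bromo-1-tosyl-1H-indol-3-yl)-2-(tert-butyldimethylsilyloxy)ethyl]-1-tosyl-1H-indole-3-carboxamide F8.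
- HF·pyridine in THF removes the silyl group without touching the sulfonamides, and the route is rejoined at 12.

**Step 9 (imidazole cyclocondensation).** Imine formation may be slow, the tosyl groups may be lost early, or an oxazole may form instead.
- The fallback sets out from 4 and builds the ring as an imidazoline through a nitro-Mannich C–C bond formation.
- Condensing 4 with racemic tert-butanesulfinamide (Ti(OEt)4, THF) gives (E)-N-[(6-bromo-1-tosyl-1H-indol-3-yl)methylidene]-2-methylpropane-2-sulfinamide F9.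
- Adding nitromethane 5 (cat. TBAF, THF) gives N-[1-(6-bromo-1-tosyl-1H-indol-3-yl)-2-nitroethyl]-2-methylpropane-2-sulfinamide F10.
- Zn with HCl in MeOH reduces the nitro group and cleaves the sulfinyl group to give 1-(6-bromo-1-tosyl-1H-indol-3-yl)ethane-1,2-diamine F11.
- Condensing F11 with aldehyde 9 and oxidising the aminal (I2, K2CO3, t-BuOH, 70 °C) gives 4-(6-bromo-1-tosyl-1H-indol-3-yl)-2-(1-tosyl-1H-indol-3-yl)-4,5-dihydro-1H-imidazole F12.
- Dehydrogenation with PhI(OAc)2/K2CO3 in DMSO brings the material back to the route at 15.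

## Further compounds
F1 | step 3 | (E)-6-bromo-3-(2-nitrovinyl)-1H-indole | O=[N+]([O-])/C=C/c1c[nH]c2cc(Br)ccc12
F2 | step 3 | 6-bromo-3-(2-nitroethyl)-1H-indole | O=[N+]([O-])CCc1c[nH]c2cc(Br)ccc12
F3 | step 3 | 6-bromotryptamine | NCCc1c[nH]c2cc(Br)ccc12
F4 | step 3 | N-[2-(6-bromo-1H-indol-3-yl)ethyl]-1-tosyl-1H-indole-3-carboxamide | O=C(NCCc1c[nH]c2cc(Br)ccc12)c1cn(S(=O)(=O)c2ccc(C)cc2)c2ccccc12
F5 | step 3 | N-[2-(6-bromo-1H-indol-3-yl)-2-oxoethyl]-1-tosyl-1H-indole-3-carboxamide | O=C(NCC(=O)c1c[nH]c2cc(Br)ccc12)c1cn(S(=O)(=O)c2ccc(C)cc2)c2ccccc12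
F6 | step 4 | (±)-6-bromo-3-[1-(tert-butyldimethylsilyloxy)-2-nitroethyl]-1-tosyl-1H-indole | CC(C)(C)[Si](C)(C)OC(C[N+](=O)[O-])c1cn(S(=O)(=O)c2ccc(C)cc2)c2cc(Br)ccc12
F7 | step 4 | (±)-2-(6-bromo-1-tosyl-1H-indol-3-yl)-2-(tert-butyldimethylsilyloxy)ethanamine | CC(C)(C)[Si](C)(C)OC(CN)c1cn(S(=O)(=O)c2ccc(C)cc2)c2cc(Br)ccc12
F8 | step 4 | (±)-N-[2-(6-bromo-1-tosyl-1H-indol-3-yl)-2-(tert-butyldimethylsilyloxy)ethyl]-1-tosyl-1H-indole-3-carboxamide | CC(C)(C)[Si](C)(C)OC(CNC(=O)c1cn(S(=O)(=O)c2ccc(C)cc2)c2ccccc12)c1cn(S(=O)(=O)c2ccc(C)cc2)c2cc(Br)ccc12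
F9 | step 9 | (E)-N-[(6-bromo-1-tosyl-1H-indol-3-yl)methylidene]-2-methylpropane-2-sulfinamide | CC(C)(C)S(=O)/N=C/c1cn(S(=O)(=O)c2ccc(C)cc2)c2cc(Br)ccc12
F10 | step 9 | N-[1-(6-bromo-1-tosyl-1H-indol-3-yl)-2-nitroethyl]-2-methylpropane-2-sulfinamide | CC(C)(C)S(=O)NC(C[N+](=O)[O-])c1cn(S(=O)(=O)c2ccc(C)cc2)c2cc(Br)ccc12
F11 | step 9 | 1-(6-bromo-1-tosyl-1H-indol-3-yl)ethane-1,2-diamine | NCC(N)c1cn(S(=O)(=O)c2ccc(C)cc2)c2cc(Br)ccc12
F12 | step 9 | 4-(6-bromo-1-tosyl-1H-indol-3-yl)-2-(1-tosyl-1H-indol-3-yl)-4,5-dihydro-1H-imidazole | Cc1ccc(cc1)S(=O)(=O)n1cc(C2CNC(=N2)c2cn(S(=O)(=O)c3ccc(C)cc3)c3ccccc23)c2ccc(Br)cc12
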